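**Retrosynthetic overview**
1. Target ⇐ global desilylation of a 1‑O‑TBS / 4,6‑O‑silylene 8‑acetate; the acrylate ⇐ Pd methoxycarbonylation of the 2‑propenyl triflate of a C7 methyl ketone.
2. C8–OH ⇐ Cu‑catalysed β‑borylation/oxidation of a 7‑acetyl‑Δ7 enone ⇐ Stille coupling of the C7 enol triflate; C6–OH ⇐ Rubottom oxidation of the Δ6 silyl enol ether from Li/NH3 reduction of a Δ5‑7‑enone (this also sets the trans ring fusion).
3. C4 carbinol ⇐ α‑epoxidation / E1cB opening of a 4‑methyl β,γ‑enone; the C4 methyl ⇐ Grignard opening of a Δ4‑ketal epoxide.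
4. C1 carbinol ⇐ ketoreductase reduction; C10 ⇐ D‑proline Hajos–Parrish–Eder–Sauer–Wiechert annulation of the triketone from 2‑methylcyclohexane‑1,3‑dione and methyl vinyl ketone.
5. Ring order: ring A is the starting dione ring; ring B is closed by the proline aldol condensation; no further ring construction.

Assumption: positions follow eudesmane numbering (C1–C5/C10 = ring A, C5–C10 = ring B, C11–C13 = acrylate, α = face opposite the C10 methyl), and an anti‑Prelog ketoreductase that accepts 5 is taken from a commercial screening panel.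

**Route**

Step 1
Reactants: 1 2-methylcyclohexane-1,3-dione; 2 methyl vinyl ketone
Product: 3 2-methyl-2-(3-oxobutyl)cyclohexane-1,3-dione
Conditions: AcOH (cat.), hydroquinone (cat.), H2O, 75 °C
Reagents that add atoms: none
Why: Michael addition of the acidic 1,3-dione to the enone gives the achiral, prochiral triketone.

Step 2
Reactants: 3 2-methyl-2-(3-oxobutyl)cyclohexane-1,3-dione
Product: 5 (R)-Wieland–Miescher ketone, via bicyclic ketol 4 (not isolated)
Conditions: D-proline (5 mol %), DMSO, rt, 5 d; recrystallise (Et2O–hexane, −20 °C) to ≥99% ee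
Reagents that add atoms: none
Why: Hajos–Parrish–Eder–Sauer–Wiechert reaction, in which the D-proline enamine of the side-chain ketone attacks one of the two enantiotopic ring carbonyls through a carboxylic-acid-directed transition state, fixing C10 as R before the ketol dehydrates.

Step 3
Reactants: 5 (R)-Wieland–Miescher ketone
Product: 6 (4aR,5R)-5-hydroxy-4a-methyl-4,4a,5,6,7,8-hexahydronaphthalen-2(3H)-one
Conditions: ketoreductase (anti-Prelog, NADPH-dependent), NADP+ (cat.), MgSO4, i-PrOH (15% v/v), KPi buffer pH 7.0, 30 °C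
Reagents that add atoms: none
Why: Enzymatic (ketoreductase) carbonyl reduction delivers hydride to the saturated C1 ketone on the face opposite the angular methyl, giving the 1β (R) carbinol, leaving the enone untouched and rejecting any residual (S)-5.

Step 4
Reactants: 6 hydroxy enone
Product: 7 TBS ether of 6
Conditions: TBSCl, imidazole, DMAP (cat.), DMF, 45 °C
Reagents that add atoms: tert-butyldimethylsilyl chloride, CC(C)(C)[Si](C)(C)Cl
Why: Silyl ether protection of the neopentyl secondary alcohol with a group that survives every later step and leaves with HF at the end.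

Step 5
Reactants: 7 TBS ether enone
Product: 8 Δ4-ene 7-ethylene ketal
Conditions: ethylene glycol, p-TsOH·H2O (3 mol %), benzene, reflux, Dean–Stark
Reagents that add atoms: ethylene glycol, OCCO
Why: Acid-catalysed ketalisation of the enone proceeds through the dienol ether and moves the double bond out of conjugation to C4=C5.

Step 6
Reactants: 8 Δ4-ene ketal
Product: 9 4α,5α-epoxy ketal
Conditions: mCPBA, NaHCO3, CH2Cl2, 0 °C; chromatographic removal of the minor β-epoxide
Reagents that add atoms: meta-chloroperbenzoic acid, OOC(=O)c1cccc(Cl)c1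
Why: Prilezhaev epoxidation takes place mainly on the α-face because the axial C10 methyl shields the β-face (these two centres are erased again in step 8).

Step 7
Reactants: 9 4α,5α-epoxy ketal
Product: 10 4β-methyl-5α-hydroxy ketal
Conditions: MeMgBr (4 equiv), CuI (10 mol %), THF, 0 → 55 °C; aq. NH4Cl
Reagents that add atoms: methylmagnesium bromide, C[Mg]Br
Why: Fürst–Plattner trans-diaxial epoxide opening at the secondary C4 by the methyl nucleophile installs the C4 methyl (the 6-methyl-steroid precedent).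

Step 8
Reactants: 10 4β-methyl-5α-hydroxy ketal
Product: 12 4α-methyl-Δ5-en-7-one, via 5α-hydroxy ketone 11 (not isolated)
Conditions: PPTS, acetone–H2O (9:1), 60 °C; then NaOMe (0.5 equiv), MeOH, rt
Reagents that add atoms: water, O
Why: Ketal hydrolysis followed by E1cB dehydration of the β-hydroxy ketone gives the conjugated enone, and C4 equilibrates through the dienolate to the equatorial methyl epimer (of no consequence).

Step 9
Reactants: 12 4α-methyl-Δ5-en-7-one
Product: 14 4-methyl-Δ4-en-7-one, via potassium dienolate 13 (not isolated)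
Conditions: KOt-Bu (6 equiv), t-BuOH, rt, 1.5 h; inverse quench into 10% aq. AcOH, 0 °C; used at once
Reagents that add atoms: none
Why: Ringold–Malhotra deconjugation, in which γ-deprotonation at C4 gives the extended dienolate and kinetic α-protonation at C6 gives the β,γ-enone with a tetrasubstituted C4=C5 bond.

Step 10
Reactants: 14 4-methyl-Δ4-en-7-one
Product: 16 4α-hydroxy-4β-methyl-Δ5-en-7-one, via 4α,5α-epoxy ketone 15 (not isolated)
Conditions: mCPBA (1.1 equiv), Na2HPO4, CH2Cl2, −10 °C; then Et3N (2 equiv), rt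
Reagents that add atoms: meta-chloroperbenzoic acid, OOC(=O)c1cccc(Cl)c1
Why: Prilezhaev epoxidation on the α-face (β-face blocked by the C10 methyl) followed by E1cB opening of the β,γ-epoxy ketone at C5–O leaves the oxygen on C4 as the 4α-OH/4β-CH3 tertiary carbinol.

Step 11
Reactants: 16 4α-hydroxy-4β-methyl-Δ5-en-7-one
Product: 18 4α,7-bis(trimethylsilyloxy)-Δ6-ene (5α-H), via dilithium enolate alkoxide 17 (not isolated)
Conditions: Li (2.5 equiv), NH3(l)–THF, −78 °C, 20 min; isoprene; evaporate NH3; TMSCl–Et3N (5 equiv each), THF, −78 → 0 °C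
Reagents that add atoms: chlorotrimethylsilane, C[Si](C)(C)Cl
Why: Dissolving-metal (Birch-type) enone reduction with axial protonation at C5 gives the trans ring fusion (5α-H), and Stork trapping of the regiospecific Δ6 enolate (and of the C4 alkoxide, which resists reductive loss) gives the silyl enol ether.

Step 12
Reactants: 18 bis(trimethylsilyl) enol ether
Product: 20 4α,6α-dihydroxy-7-ketone, via 4α,6α-bis(trimethylsilyloxy) ketone 19 (not isolated)
Conditions: mCPBA (1.05 equiv), NaHCO3, CH2Cl2–hexane, −20 °C; then AcOH–THF–H2O (3:1:1), rt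
Reagents that add atoms: meta-chloroperbenzoic acid, OOC(=O)c1cccc(Cl)c1
Why: Rubottom oxidation, in which the enol ether is epoxidised from the α-face (the β-face of C6 is screened by both axial methyls on C4 and C10) and silyl migration gives the equatorial 6α-oxygen before mild acid removes the TMS groups.

Step 13
Reactants: 20 4α,6α-dihydroxy-7-ketone
Product: 21 4α,6α-O-(di-tert-butylsilylene)-7-ketone
Conditions: t-Bu2Si(OTf)2 (1.1 equiv), 2,6-lutidine (3 equiv), CH2Cl2, 0 °C
Reagents that add atoms: di-tert-butylsilyl bis(trifluoromethanesulfonate), CC(C)(C)[Si](OS(=O)(=O)C(F)(F)F)(OS(=O)(=O)C(F)(F)F)C(C)(C)C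
Why: The peri-diequatorial 1,3-diol closes a six-membered dioxasilinane (cyclic silylene protection) that masks both hydroxyls in one step and is HF-labile.

Step 14
Reactants: 21 silylene ketone
Product: 23 Δ7-en-7-yl triflate, via potassium Δ7-enolate 22 (not isolated)
Conditions: KHMDS (1.2 equiv), THF, −78 °C; PhNTf2 (1.3 equiv), −78 → −20 °C
Reagents that add atoms: N-phenylbis(trifluoromethanesulfonimide), O=S(=O)(N(c1ccccc1)S(=O)(=O)C(F)(F)F)C(F)(F)F
Why: Kinetic enolisation occurs at the C8 methylene (C6 is oxygenated and its axial hydrogen is buried between two axial methyls) and O-triflation gives the enol triflate.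

Step 15
Reactants: 23 Δ7-en-7-yl triflate
Product: 25 7-acetyl-Δ7-ene, via 7-(1-ethoxyvinyl) diene 24 (not isolated)
Conditions: tributyl(1-ethoxyvinyl)stannane (1.5 equiv), Pd(PPh3)4 (5 mol %), LiCl (3 equiv), 1,4-dioxane, 90 °C; then 5% aq. oxalic acid, THF, rt
Reagents that add atoms: tributyl(1-ethoxyvinyl)stannane, CCCC[Sn](CCCC)(CCCC)C(=C)OCC; water, O
Why: Stille cross-coupling of the enol triflate with an acyl-anion equivalent followed by enol ether hydrolysis attaches C11/C13 as a methyl ketone conjugated to C7=C8.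

Step 16
Reactants: 25 7-acetyl-Δ7-ene
Product: 27 8α-hydroxy-7β-acetyl compound, via 8α-pinacolboryl ketone 26 (not isolated)
Conditions: B2pin2 (1.2 equiv), CuCl (10 mol %), DPEphos (10 mol %), NaOt-Bu (15 mol %), MeOH (2 equiv), THF, rt; then NaBO3·4H2O, THF–H2O, rt
Reagents that add atoms: bis(pinacolato)diboron, CC1(C)OB(OC1(C)C)B1OC(C)(C)C(C)(C)O1 (boron of 26); sodium perborate, [Na+].[Na+].O[B-]1(O)OO[B-](O)(O)OO1 (oxygen of 27)
Why: Copper-catalysed conjugate borylation adds boron to C8 from the α-face (the β-face is 1,3-shielded by the C10 methyl), perborate oxidation retains configuration, and the epimerisable C7 settles with the acetyl group equatorial (β) between two equatorial oxygens.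

Step 17
Reactants: 27 8α-hydroxy ketone
Product: 28 8α-triethylsilyl ether
Conditions: TESCl, imidazole, DMAP (cat.), DMF, 0 °C → rt
Reagents that add atoms: chlorotriethylsilane, CC[Si](CC)(CC)Cl
Why: Temporary silyl protection of the β-hydroxy ketone prevents elimination or acyl transfer during the next enolisation and can later be removed selectively.

Step 18
Reactants: 28 8α-triethylsilyl ether
Product: 30 2-propenyl triflate, via potassium methyl-ketone enolate 29 (not isolated)
Conditions: KHMDS (1.2 equiv), THF, −78 °C; PhNTf2 (1.3 equiv), −78 → −20 °C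
Reagents that add atoms: N-phenylbis(trifluoromethanesulfonimide), O=S(=O)(N(c1ccccc1)S(=O)(=O)C(F)(F)F)C(F)(F)F
Why: Kinetic deprotonation of the methyl group (the C7 methine is hindered and flanked by two silyloxy carbons) and O-triflation give the terminal enol triflate without touching the C7 stereocentre.

Step 19
Reactants: 30 2-propenyl triflate
Product: 31 methyl acrylate with 8α-OTES
Conditions: Pd(OAc)2 (10 mol %), dppp (12 mol %), Et3N (3 equiv), CO (1 atm), MeOH–DMF (1:2), 60 °C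
Reagents that add atoms: carbon monoxide, [C-]#[O+]; methanol, CO
Why: Palladium-catalysed alkoxycarbonylation of the alkenyl triflate introduces C12 as the methyl ester and completes the α-substituted acrylate.

Step 20
Reactants: 31 methyl acrylate with 8α-OTES
Product: 32 8α-hydroxy acrylate
Conditions: PPTS (0.2 equiv), MeOH–CH2Cl2 (1:1), 0 °C
Reagents that add atoms: none
Why: Acid-catalysed methanolysis removes only the most labile silyl ether (secondary TES), leaving the TBS ether and the silylene in place.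

Step 21
Reactants: 32 8α-hydroxy acrylate
Product: 33 8α-acetate
Conditions: Ac2O, pyridine, DMAP (cat.), CH2Cl2, 0 °C → rt
Reagents that add atoms: acetic anhydride, CC(=O)OC(C)=O
Why: DMAP-catalysed acylation of the only free hydroxyl places the acetate on O8.

Step 22
Reactants: 33 8α-acetate
Product: 34 CNP0272656.1 (methyl 8α-acetoxy-1β,4α,6α-trihydroxyeudesm-11(13)-en-12-oate)
Conditions: HF·pyridine (excess), pyridine, THF, 0 °C → rt; cold aq. NaHCO3 quench
Reagents that add atoms: none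
Why: Buffered fluoride desilylation removes the TBS ether and the silylene under non-basic conditions, so the acetate, the acrylate and the lactonisation-prone 6-OH/ester pair survive.

**Compound list**
1 | 2-methylcyclohexane-1,3-dione | CC1C(=O)CCCC1=O | starting material
2 | methyl vinyl ketone (but-3-en-2-one) | CC(=O)C=C | starting material
3 | 2-methyl-2-(3-oxobutyl)cyclohexane-1,3-dione | CC(=O)CCC1(C)C(=O)CCCC1=O | intermediate
4 | cis-fused ketol, 4a-hydroxy-8a-methyl-octahydronaphthalene-1,6-dione (OH cis to CH3) | C[C@@]12CCC(=O)C[C@]1(O)CCCC2=O | intermediate (not isolated)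
5 | (R)-Wieland–Miescher ketone, (8aR)-8a-methyl-3,4,8,8a-tetrahydronaphthalene-1,6(2H,7H)-dione | C[C@@]12CCC(=O)C=C1CCCC2=O | intermediate
6 | (4aR,5R)-5-hydroxy-4a-methyl-4,4a,5,6,7,8-hexahydronaphthalen-2(3H)-one (1β-OH, cis to CH3) | C[C@@]12CCC(=O)C=C1CCC[C@H]2O | intermediate
7 | 1β-TBS ether of 6 (Δ5-en-7-one) | C[C@@]12CCC(=O)C=C1CCC[C@H]2O[Si](C)(C)C(C)(C)C | intermediate
8 | 1β-TBSO-10β-methyl-octal-4(5)-en-7-one ethylene ketal | C[C@@]12CCC3(OCCO3)CC1=CCC[C@H]2O[Si](C)(C)C(C)(C)C | intermediate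
9 | 4α,5α-epoxide of 8 | C[C@@]12CCC3(OCCO3)C[C@]14O[C@@H]4CC[C@H]2O[Si](C)(C)C(C)(C)C | intermediate
10 | 1β-TBSO-5α-hydroxy-4β,10β-dimethyl-decalin-7-one ethylene ketal | C[C@@]12CCC3(OCCO3)C[C@@]1(O)[C@@H](C)CC[C@H]2O[Si](C)(C)C(C)(C)C | intermediate
11 | 1β-TBSO-5α-hydroxy-4β,10β-dimethyl-decalin-7-one | C[C@@]12CCC(=O)C[C@@]1(O)[C@@H](C)CC[C@H]2O[Si](C)(C)C(C)(C)C | intermediate (not isolated)
12 | 1β-TBSO-4α,10β-dimethyl-octal-5-en-7-one | C[C@@]12CCC(=O)C=C1[C@H](C)CC[C@H]2O[Si](C)(C)C(C)(C)C | intermediate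
13 | potassium 4(5),6-dienolate of 12 | C[C@@]12CCC(O[K])=CC1=C(C)CC[C@H]2O[Si](C)(C)C(C)(C)C | intermediate (not isolated)
14 | 1β-TBSO-4,10β-dimethyl-octal-4(5)-en-7-one (β,γ-enone) | C[C@@]12CCC(=O)CC1=C(C)CC[C@H]2O[Si](C)(C)C(C)(C)C | intermediate
15 | 4α,5α-epoxy-4β-methyl-7-ketone | C[C@@]12CCC(=O)C[C@]14O[C@]4(C)CC[C@H]2O[Si](C)(C)C(C)(C)C | intermediate (not isolated)
16 | 1β-TBSO-4α-hydroxy-4β,10β-dimethyl-octal-5-en-7-one | C[C@@]12CCC(=O)C=C1[C@](C)(O)CC[C@H]2O[Si](C)(C)C(C)(C)C | intermediate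
17 | dilithium Δ6-enolate/C4-alkoxide (5α-H) | C[C@@]12CCC(O[Li])=C[C@H]1[C@](C)(O[Li])CC[C@H]2O[Si](C)(C)C(C)(C)C | intermediate (not isolated)
18 | 1β-TBSO-4α,7-bis(TMSO)-4β,10β-dimethyl-5α-octal-6-ene | C[C@@]12CCC(O[Si](C)(C)C)=C[C@H]1[C@](C)(O[Si](C)(C)C)CC[C@H]2O[Si](C)(C)C(C)(C)C | intermediate
19 | 1β-TBSO-4α,6α-bis(TMSO)-trans-decalin-7-one | C[C@@]12CCC(=O)[C@H](O[Si](C)(C)C)[C@H]1[C@](C)(O[Si](C)(C)C)CC[C@H]2O[Si](C)(C)C(C)(C)C | intermediate (not isolated)
20 | 1β-TBSO-4α,6α-dihydroxy-4β,10β-dimethyl-trans-decalin-7-one | C[C@@]12CCC(=O)[C@H](O)[C@H]1[C@](C)(O)CC[C@H]2O[Si](C)(C)C(C)(C)C | intermediate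
21 | 4α,6α-O-(di-tert-butylsilylene) derivative of 20 | C[C@@]12CCC(=O)[C@@H]3O[Si](C(C)(C)C)(C(C)(C)C)O[C@](C)(CC[C@H]2O[Si](C)(C)C(C)(C)C)[C@@H]13 | intermediate
22 | potassium Δ7(8)-enolate of 21 | C[C@@]12CC=C(O[K])[C@@H]3O[Si](C(C)(C)C)(C(C)(C)C)O[C@](C)(CC[C@H]2O[Si](C)(C)C(C)(C)C)[C@@H]13 | intermediate (not isolated)
23 | Δ7(8)-en-7-yl triflate | C[C@@]12CC=C(OS(=O)(=O)C(F)(F)F)[C@@H]3O[Si](C(C)(C)C)(C(C)(C)C)O[C@](C)(CC[C@H]2O[Si](C)(C)C(C)(C)C)[C@@H]13 | intermediate
24 | 7-(1-ethoxyvinyl)-Δ7(8)-ene | C[C@@]12CC=C(C(=C)OCC)[C@@H]3O[Si](C(C)(C)C)(C(C)(C)C)O[C@](C)(CC[C@H]2O[Si](C)(C)C(C)(C)C)[C@@H]13 | intermediate (not isolated)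
25 | 7-acetyl-Δ7(8)-ene (C11 ketone, C13 methyl) | C[C@@]12CC=C(C(C)=O)[C@@H]3O[Si](C(C)(C)C)(C(C)(C)C)O[C@](C)(CC[C@H]2O[Si](C)(C)C(C)(C)C)[C@@H]13 | intermediate
26 | 8α-(pinacolboryl)-7β-acetyl compound | C[C@@]12C[C@H](B4OC(C)(C)C(C)(C)O4)[C@@H](C(C)=O)[C@@H]3O[Si](C(C)(C)C)(C(C)(C)C)O[C@](C)(CC[C@H]2O[Si](C)(C)C(C)(C)C)[C@@H]13 | intermediate (not isolated)
27 | 8α-hydroxy-7β-acetyl compound (7α-H) | C[C@@]12C[C@H](O)[C@@H](C(C)=O)[C@@H]3O[Si](C(C)(C)C)(C(C)(C)C)O[C@](C)(CC[C@H]2O[Si](C)(C)C(C)(C)C)[C@@H]13 | intermediate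
28 | 8α-triethylsilyl ether of 27 | C[C@@]12C[C@H](O[Si](CC)(CC)CC)[C@@H](C(C)=O)[C@@H]3O[Si](C(C)(C)C)(C(C)(C)C)O[C@](C)(CC[C@H]2O[Si](C)(C)C(C)(C)C)[C@@H]13 | intermediate
29 | potassium enolate of the methyl ketone 28 (C11=C13) | C[C@@]12C[C@H](O[Si](CC)(CC)CC)[C@@H](C(=C)O[K])[C@@H]3O[Si](C(C)(C)C)(C(C)(C)C)O[C@](C)(CC[C@H]2O[Si](C)(C)C(C)(C)C)[C@@H]13 | intermediate (not isolated)
30 | 2-propenyl (C11) triflate | C[C@@]12C[C@H](O[Si](CC)(CC)CC)[C@@H](C(=C)OS(=O)(=O)C(F)(F)F)[C@@H]3O[Si](C(C)(C)C)(C(C)(C)C)O[C@](C)(CC[C@H]2O[Si](C)(C)C(C)(C)C)[C@@H]13 | intermediate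
31 | methyl 1β-TBSO-4α,6α-O-(di-tert-butylsilylene)-8α-TESO-eudesm-11(13)-en-12-oate | C[C@@]12C[C@H](O[Si](CC)(CC)CC)[C@@H](C(=C)C(=O)OC)[C@@H]3O[Si](C(C)(C)C)(C(C)(C)C)O[C@](C)(CC[C@H]2O[Si](C)(C)C(C)(C)C)[C@@H]13 | intermediate
32 | 8α-hydroxy analogue of 31 | C[C@@]12C[C@H](O)[C@@H](C(=C)C(=O)OC)[C@@H]3O[Si](C(C)(C)C)(C(C)(C)C)O[C@](C)(CC[C@H]2O[Si](C)(C)C(C)(C)C)[C@@H]13 | intermediate
33 | 8α-acetate of 32 | C[C@@]12C[C@H](OC(C)=O)[C@@H](C(=C)C(=O)OC)[C@@H]3O[Si](C(C)(C)C)(C(C)(C)C)O[C@](C)(CC[C@H]2O[Si](C)(C)C(C)(C)C)[C@@H]13 | intermediate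
34 | CNP0272656.1, methyl 8α-acetoxy-1β,4α,6α-trihydroxyeudesm-11(13)-en-12-oate | C=C(C(=O)OC)[C@H]1[C@H](O)[C@@H]2[C@@](C)(C[C@@H]1OC(C)=O)[C@H](O)CC[C@@]2(C)O | target

**Totals**
Total step count: 22. Longest linear sequence: 22 steps (fully linear from 1 and 2).

**Three steps most likely to fail**

Step 10 (face selectivity of the peracid on the tetrasubstituted β,γ-alkene, and the lability of 14). The fallback sets out from 14 and replaces the undirected epoxidation by a hydroxyl-directed one. L-Selectride (THF, −78 °C) reduces the ketone to the axial homoallylic 7α-alcohol F1. VO(acac)2/t-BuOOH (CH2Cl2, 0 °C) then delivers oxygen from that alcohol to the α-face to give the 4α,5α-epoxy 7α-alcohol F2. Dess–Martin periodinane (NaHCO3, CH2Cl2) returns the ketone, which is compound 15, and Et3N carries it on to 16 as in the route.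

Step 11 (dissolving-metal reduction of a γ-hydroxy enone: possible loss of the C4 oxygen, over-reduction or imperfect trans selectivity). The fallback sets out from 16 and uses hydroboration instead of reduction plus Rubottom oxidation. Luche reduction (NaBH4, CeCl3·7H2O, MeOH, −78 °C) gives the allylic 4α,7β-diol F3 (C7 configuration is of no consequence). BH3·THF followed by NaOH/H2O2 adds H to C5 and B to C6 from the α-face, as in Δ5-steroids, to give the trans-fused 4α,6α,7β-triol F4. TEMPO (cat.)/PhI(OAc)2 in CH2Cl2 then oxidises the unhindered C7 carbinol in preference to the peri-shielded C6 carbinol and gives compound 20.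

Step 16 (facial selectivity and reactivity of the conjugate borylation next to the silylene). The fallback sets out from 25 and uses an epoxide as the oxygen source. Weitz–Scheffer epoxidation (t-BuOOH, DBU, CH2Cl2, rt) gives the 7α,8α-epoxy ketone F5. SmI2 (THF–MeOH, −90 °C) cleaves the Cα–O bond reductively and, after equilibration of C7, gives the 8α-hydroxy ketone 27.

**Further compounds**
F1 | step 10 | 1β-TBSO-4,10β-dimethyl-octal-4(5)-en-7α-ol | C[C@@]12CC[C@H](O)CC1=C(C)CC[C@H]2O[Si](C)(C)C(C)(C)C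
F2 | step 10 | 4α,5α-epoxy-4β-methyl-7α-ol | C[C@@]12CC[C@H](O)C[C@]14O[C@]4(C)CC[C@H]2O[Si](C)(C)C(C)(C)C
F3 | step 11 | 1β-TBSO-4β,10β-dimethyl-octal-5-ene-4α,7β-diol | C[C@@]12CC[C@@H](O)C=C1[C@](C)(O)CC[C@H]2O[Si](C)(C)C(C)(C)C
F4 | step 11 | 1β-TBSO-4β,10β-dimethyl-trans-decalin-4α,6α,7β-triol | C[C@@]12CC[C@@H](O)[C@H](O)[C@H]1[C@](C)(O)CC[C@H]2O[Si](C)(C)C(C)(C)C
F5 | step 16 | 7α,8α-epoxy-7β-acetyl silylene compound | C[C@@]12C[C@@H]4O[C@]4(C(C)=O)[C@@H]3O[Si](C(C)(C)C)(C(C)(C)C)O[C@](C)(CC[C@H]2O[Si](C)(C)C(C)(C)C)[C@@H]13
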